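Remark: the target is taken as drawn, an achiral compound. TIPS = triisopropylsilyl. In compound names "Bf" stands for the 7-(2-methylbut-3-en-2-yl)-4,6-bis[(triisopropylsilyl)oxy]-1-benzofuran-2-yl group. Benzofuran atoms are numbered O1 to C7a; atoms of the aryl ring carry primes, C1' being bonded to C2.

## Analysis of the target

Artopetelin C (25) is a 2-arylbenzofuran of four rings. Ring A is the benzo ring, with hydroxyls on C4 and C6 and a 2-methylbut-3-en-2-yl (1,1-dimethylallyl) group on C7. Ring B is the furan, ring C a pentasubstituted benzene bonded through C1' to C2, and ring D a 2,2-dimethyldihydropyran fused to ring C through the oxygen on C5' and a CH2 on C6'. Ring C also carries a prenyl group on C2' and a hydroxyl on C3', and C4' is its only CH. There is no stereocenter and no configured double bond, so every difficulty is one of regiochemistry and chemoselectivity. The sensitive groups are the three free phenols on electron-rich rings (air oxidation), the prenyl group next to the C3' hydroxyl and the 1,1-dimethylallyl group next to the C6 hydroxyl (both close to cyclic ethers under acid), and the nucleophilic C3 of the furan. The synthesis is hard because three C5 units in three different forms must sit next to phenols of similar reactivity, and because the C2–C1' bond is flanked on ring C by carbon substituents on C2' and C6'. The strategy rests on ring C: its oxygens are meta (C3', C5') and C1', C2' and C6' carry carbon, the pattern of a resorcinol folded from a linear chain. C6', C5', C4', C3', C2' and C1' map onto C2 to C7 of a 3,5,7-trioxoheptanoate whose C7 ketone bears the benzofuran, whose C6 bears the prenyl group and whose ester carbon becomes the benzylic CH2 of ring D.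

## Retrosynthetic reasoning

**25 from 24.** The last operation should only unveil phenols, because the free triphenol is oxidizable and acid-labile. All three phenols are therefore carried as silyl ethers in 24 and released together by fluoride, a reagent that touches neither alkene nor the two ethers.

**24 from 21 and 22.** Ring D is cut at the O–C(CH3)2 bond and at the CH2–CH2 bond. This returns the four-carbon unit to 22 and leaves on ring C a hydroxymethyl group ortho to the C5' phenol, as in 21. Forward, 21 must lose its benzylic hydroxyl to the o-quinone methide 23, which is trapped by 22 in a [4+2] cycloaddition. The cut is made here because it distinguishes the C5 unit of ring D from the open prenyl group on C2' without any acid-mediated phenol–alkene closure.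

**21 from 20 and 19.** The hydroxymethyl group is the reduced form of an ester on C6', so 21 goes back to 20 and, by removal of one silyl group, to the resorcylate 19. The silyl group on the C3' oxygen is put on first because a benzylic alcohol with both an ortho and a para free hydroxyl condenses with itself very easily. In 19 only that oxygen is free of a hydrogen bond to the ester, so it can be addressed selectively.

**19 from 15.** Ring C is cut at C1'–C6' and unrolled into the chain of 17, whose masked form is the diketo-dioxinone 15. This is the central disconnection: every substituent of ring C is then fixed by its position on an open chain, and no aromatic substitution on a crowded ring is needed. Forward, the dioxinone must open to the ester 17, and the ester α-carbon must add to the benzofuranyl ketone and aromatize by dehydration.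

**15 from 10 and 14.** The chain is cut between the benzofuranyl carbonyl carbon and the prenyl-bearing methine. This separates ring A (as the N-methoxy-N-methyl amide 10) from the whole of the future ring C (as the keto-dioxinone 14) and makes the route convergent. Forward, the dianion of 14 must be acylated at its terminal carbon once and only once.

**14 from 13 and 2; 13 from 11 and 12.** The prenyl group is removed from the terminal carbon of the ketone, leading to 13 and the same bromide 2 that serves ring A. Compound 13 is the γ-acylation product of the dienolate of 11 with 12. The prenyl group is placed before the acylation of step 8 because after it two methylene groups of similar acidity would compete.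

**10 from 9; 9 from 6 and 7.** Ring B is cut at O1–C2 and C2=C3. Both bonds form in one operation from the salicylaldehyde 6 and 7: O-alkylation, then condensation of the ester methylene with the formyl group. The ester of 9 is exchanged for the amide of 10 so that the acylation of step 8 stops at the ketone.

**6 from 5; 5 from 3; 3 from 1 and 2.** The silyl groups of 6 are removed to give the triol 5. The quaternary benzylic carbon of 5 is traced back to the ether oxygen of 3 through a [3,3] shift, which is the only simple way to attach the allyl unit by its substituted end. The ether is put on the C4 oxygen of 1 because both ortho positions are then equivalent and the para position is blocked, so the shift has one outcome. The oxygen needed for ring B is then the one left free in 6 because it is the most hindered and the most strongly hydrogen-bonded.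

## Alternatives that were turned down

**Alternative 1:** Ring A is cut at C3a–C4, C4–C5 and C6–C7, leading to the furyl diazomethyl ketone A1 (ring C and ring D complete, C3' oxygen as pivalate) and the silyloxyalkyne A2. Forward, Wolff rearrangement of A1 gives a furylketene that adds to A2 in a [2+2] cycloaddition. The cyclobutenone opens and the dienylketene closes in a six-electron electrocyclization onto furan C3, giving the phenol A3.
- For it: ring A is made in one operation, and its two oxygens emerge differentiated (C4 free, C6 silylated). On this point it is stronger than the chosen route, which relies on steric discrimination in step 3.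
- Against it: C7 of A3 carries hydrogen. The 1,1-dimethylallyl group would have to be added afterwards by a prenyl ether shift from the C6 oxygen, where C5 competes with C7, on the fully assembled and heat-sensitive skeleton. The ketene and carbene intermediates also meet the prenyl double bond of ring C. Ring C, the hard part, must still be made beforehand by stepwise aromatic chemistry.
- Comparison: the chosen route settles C7 early by a shift on the symmetric ether 3 and builds ring C from a chain in step 9.

**Alternative 2:** Ring B is cut at C2=C3, leading to the phosphonium salt A4, in which the ring A phenol is esterified with the complete ring C acid. Forward, base gives the benzylic ylide, which attacks its own ester carbonyl; extrusion of phosphorus as its oxide closes the furan and gives the tris-silyl ether A5.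
- For it: this closure is a dependable way to 2-arylbenzofurans, the union is late, and only a desilylation follows. In convergence and in the shortness of the endgame it is stronger than the chosen route, which needs four steps after its key step.
- Against it: the acid part of A4 has its carboxyl between the prenyl group and the ring D CH2, and the phenol to be acylated sits next to the 1,1-dimethylallyl group. Both the esterification and the ylide attack on a doubly ortho-blocked carbonyl are hindered. The ring C acid needs its five substituents placed one by one by aromatic substitution, each a regiochemical question.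
- Comparison: the chosen route offers in exchange a ring C whose substitution pattern is fixed by the chain in 15 and cannot come out wrong.

**Alternative 3:** Ring A is cut at C5–C6, leading to the furan A6, which has an acetyl group on furan C3 and, on furan C2, an ester side chain whose α-carbon already bears the 1,1-dimethylallyl group. Forward, an alkoxide base forms the acetyl enolate, which attacks the side-chain ester; the cyclic diketone tautomerizes to the 4,6-diol A7.
- For it: C7 is substituted before ring A exists, so no allyl shift and no protection of ring A are needed, and one desilylation ends the synthesis. On these points it is stronger than the chosen route.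
- Against it: the ester carbonyl of A6 is next to a carbon that bears a quaternary centre, so the acyl substitution is hindered. That carbon is also the most acidic site, and its deprotonation turns the electrophile into an enolate. A6, a trisubstituted furan carrying the complete ring C, is long to make, and ring C again comes from stepwise aromatic chemistry.
- Comparison: the chosen route reaches its precursor 15 from two simple fragments, each made in a few steps, and leaves the risk in one ring-forming step of a well-understood type.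

Key step: step 9

## Route

Step 1
Reactants: 1 phloroglucinaldehyde (2,4,6-trihydroxybenzaldehyde); 2 prenyl bromide (1-bromo-3-methylbut-2-ene)
Product: 3 prenyl ether 2,6-dihydroxy-4-[(3-methylbut-2-en-1-yl)oxy]benzaldehyde
Conditions: K2CO3 (1.0 equiv), 2 (1.0 equiv), acetone, 0 °C → rt
Reagents that add atoms: prenyl bromide (2), CC(C)=CCBr
Why: Williamson etherification; the C4 hydroxyl, para to the formyl group and not held in a hydrogen bond, is the most acidic and is ionized first by one equivalent of carbonate, while the two chelated ortho hydroxyls stay protonated; the aprotic medium favours O- over C-alkylation.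

Step 2
Reactants: 3 prenyl ether
Product: 5 triol 2,4,6-trihydroxy-3-(2-methylbut-3-en-2-yl)benzaldehyde, via dienone 4 (not isolated)
Conditions: PhNEt2, 190 °C, Ar
Reagents that add atoms: none
Why: Aromatic Claisen rearrangement; the [3,3] shift inverts the allyl unit, so the ring receives the quaternary carbon, and because C3 and C5 are equivalent and the para position is blocked by the formyl group only one product can form. Dienone 4 tautomerizes to the phenol, and the basic solvent should suppress acid-induced closure of a phenol onto the new alkene.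

Step 3
Reactants: 5 triol
Product: 6 salicylaldehyde 2-hydroxy-3-(2-methylbut-3-en-2-yl)-4,6-bis[(triisopropylsilyl)oxy]benzaldehyde
Conditions: TIPSCl (2.2 equiv), imidazole, DMF, 0 °C → rt
Reagents that add atoms: chlorotriisopropylsilane, CC(C)[Si](Cl)(C(C)C)C(C)C
Why: Silylation of phenols; the C2 hydroxyl is both chelated to the formyl group and wedged between it and the quaternary carbon, so the bulky silyl chloride should stop after the C4 and C6 oxygens and leave free exactly the oxygen that becomes O1.

Step 4
Reactants: 6 salicylaldehyde; 7 ethyl bromoacetate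
Product: 9 benzofuran ester ethyl 7-(2-methylbut-3-en-2-yl)-4,6-bis[(triisopropylsilyl)oxy]-1-benzofuran-2-carboxylate, via aryloxyacetate 8 (not isolated)
Conditions: K2CO3, MeCN, 70 °C; then DBU (0.3 equiv), 4 Å MS, 80 °C
Reagents that add atoms: ethyl bromoacetate (7), CCOC(=O)CBr
Why: Rap–Stoermer-type sequence: O-alkylation of the single free phenol gives 8, whose ester methylene condenses with the neighbouring formyl group (intramolecular aldol, then dehydration) to give the aromatic furan. Acetonitrile and a moderate temperature are chosen to spare the aryl silyl ethers.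

Step 5
Reactants: 9 benzofuran ester
Product: 10 amide N-methoxy-N-methyl-7-(2-methylbut-3-en-2-yl)-4,6-bis[(triisopropylsilyl)oxy]-1-benzofuran-2-carboxamide
Conditions: MeNH(OMe)·HCl, i-PrMgCl, THF, −20 → 0 °C
Reagents that add atoms: N,O-dimethylhydroxylamine hydrochloride, CNOC.Cl
Why: Direct aminolysis of the ester by the magnesium amide of N,O-dimethylhydroxylamine; the chelated adduct does not react further, and aryl silyl ethers and both alkenes are inert to the reagent.

Step 6
Reactants: 11 trimethyldioxinone (2,2,6-trimethyl-4H-1,3-dioxin-4-one); 12 acetyl chloride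
Product: 13 acetonyl dioxinone 2,2-dimethyl-6-(2-oxopropyl)-4H-1,3-dioxin-4-one
Conditions: LiN(SiMe3)2 (2.0 equiv), 11 (2.0 equiv), THF, −78 °C; AcCl (1.0 equiv), −78 → −20 °C; aq. NH4Cl
Reagents that add atoms: acetyl chloride (12), CC(=O)Cl
Why: The lithium dienolate formed at the C6 methyl group is C-acylated at its γ-carbon; the second equivalent of dienolate absorbs the proton of the more acidic product, which is why it is used in excess.

Step 7
Reactants: 13 acetonyl dioxinone; 2 prenyl bromide
Product: 14 keto-dioxinone 2,2-dimethyl-6-(6-methyl-2-oxohept-5-en-1-yl)-4H-1,3-dioxin-4-one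
Conditions: LiN(i-Pr)2 (2.1 equiv), THF, −78 °C; 2 (1.0 equiv), −78 → 0 °C; AcOH
Reagents that add atoms: prenyl bromide (2), CC(C)=CCBr
Why: Dianion alkylation of a 1,3-dicarbonyl-type compound; the second deprotonation takes place at the methyl group, and this terminal, less stabilized carbanion is the site that attacks the allylic bromide, while the doubly stabilized internal position stays untouched.

Step 8
Reactants: 14 keto-dioxinone; 10 amide
Product: 15 diketo-dioxinone 6-[4-Bf-3-(3-methylbut-2-en-1-yl)-2,4-dioxobutyl]-2,2-dimethyl-4H-1,3-dioxin-4-one (racemic)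
Conditions: 14 (2.2 equiv), LiN(i-Pr)2 (4.4 equiv), THF, −78 °C; then 10, −78 → −20 °C; AcOH
Reagents that add atoms: none
Why: Crossed Claisen-type C-acylation of the dianion of 14 at its terminal carbon; the N-methoxy-N-methyl amide forms a chelated tetrahedral adduct that collapses only on work-up, so the ketone is not attacked a second time. The new methine is racemic and enolizable, which is of no consequence because it becomes an aromatic carbon.

Step 9
Reactants: 15 diketo-dioxinone
Product: 19 resorcylate methyl 2-Bf-4,6-dihydroxy-3-(3-methylbut-2-en-1-yl)benzoate, via acylketene 16 (not isolated), via triketo ester 17 (not isolated), via aldol adduct 18 (not isolated)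
Conditions: PhMe–MeOH (10:1), 110 °C, sealed tube; evaporate; Et3N, 4 Å MS, CH2Cl2, rt
Reagents that add atoms: methanol, CO
Why: Heating causes a retro-[4+2] fragmentation of the dioxinone that expels acetone and leaves acylketene 16, which the large excess of methanol captures as the 3,5,7-triketo ester 17. Triethylamine then enolizes the β-keto ester end, whose α-carbon adds to the benzofuranyl ketone (intramolecular aldol, forming C1'–C6' and giving 18); β-elimination of water and two enolizations deliver the aromatic ring. The closest known reaction type is the cyclization–aromatization of triketo esters released from diketo-dioxinones to 6-substituted resorcylates. Ring C closes by a 6-exo-trig attack of the enolate carbon on the ketone carbonyl. No stereocenter survives: the methine of 15 and the two sp3 centres of 18 all become aromatic carbons. The step needs C-aldol at the ester α-carbon in preference to Claisen attack of the prenyl-bearing carbon on the ester, to O-cyclization to pyranones and to retro-Claisen cleavage of the diketone. The prenyl group makes the competing carbon nucleophile tertiary and hindered and its cyclization product unable to aromatize; the aldol is reversible while the dehydration is not; and a non-nucleophilic amine in an aprotic solvent offers no alkoxide for cleavage. The 2-alkyl-1,3-diketone should also stay largely in its diketo form, which keeps the aryl ketone electrophilic.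

Step 10
Reactants: 19 resorcylate
Product: 20 silyl ether methyl 2-Bf-6-hydroxy-3-(3-methylbut-2-en-1-yl)-4-[(triisopropylsilyl)oxy]benzoate
Conditions: TIPSCl (1.1 equiv), imidazole, DMF, 0 °C → rt
Reagents that add atoms: chlorotriisopropylsilane, CC(C)[Si](Cl)(C(C)C)C(C)C
Why: Selective silylation; the hydroxyl ortho to the ester is locked in a hydrogen bond, so the para hydroxyl reacts. Masking it removes the para-quinone methide pathway and the free phenol next to the prenyl group before the reduction and the hot step.

Step 11
Reactants: 20 silyl ether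
Product: 21 salicyl alcohol 3-Bf-2-(hydroxymethyl)-4-(3-methylbut-2-en-1-yl)-5-[(triisopropylsilyl)oxy]phenol
Conditions: LiAlH4, THF, 0 °C → rt; aq. potassium sodium tartrate work-up
Reagents that add atoms: none
Why: Hydride reduction of a salicylate ester to the benzylic alcohol; the small hydride reaches the flanked ester, and keeping the mixture at or below room temperature should prevent the aluminate of the product from eliminating and being reduced further to a methyl group.

Step 12
Reactants: 21 salicyl alcohol; 22 isobutene (2-methylpropene)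
Product: 24 tris-silyl ether 2-{2,2-dimethyl-6-(3-methylbut-2-en-1-yl)-7-[(triisopropylsilyl)oxy]-3,4-dihydro-2H-chromen-5-yl}-7-(2-methylbut-3-en-2-yl)-4,6-bis[(triisopropylsilyl)oxy]-1-benzofuran, via quinone methide 23 (not isolated)
Conditions: 22 (large excess, condensed), PhMe (dilute), sealed tube, 150 °C
Reagents that add atoms: isobutene (22), CC(C)=C
Why: Thermal 1,4-dehydration of the o-hydroxybenzyl alcohol gives o-quinone methide 23, which is trapped by the alkene in an inverse-demand hetero-Diels–Alder reaction. The unsubstituted alkene carbon bonds to the exocyclic methylene and the oxygen to the carbon that best carries positive charge, which gives the 2,2-dimethyl pattern of ring D; the neutral medium leaves the silyl ethers and both side-chain alkenes untouched.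

Step 13
Reactants: 24 tris-silyl ether
Product: 25 artopetelin C 2-[7-hydroxy-2,2-dimethyl-6-(3-methylbut-2-en-1-yl)-3,4-dihydro-2H-chromen-5-yl]-7-(2-methylbut-3-en-2-yl)-1-benzofuran-4,6-diol
Conditions: Bu4NF (3.5 equiv), AcOH (3.5 equiv), THF, 0 °C → rt, Ar
Reagents that add atoms: none
Why: Fluoride-induced cleavage of the three aryl silyl ethers, driven by the Si–F bond; the acetic acid buffer protonates the phenoxides at once to limit oxidation, and it is too weak an acid to close either allyl group onto its neighbouring phenol.

## Compound list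

1 | 2,4,6-trihydroxybenzaldehyde | O=Cc1c(O)cc(O)cc1O | starting material
2 | prenyl bromide (1-bromo-3-methylbut-2-ene) | CC(C)=CCBr | starting material
3 | 2,6-dihydroxy-4-[(3-methylbut-2-en-1-yl)oxy]benzaldehyde | O=Cc1c(O)cc(OCC=C(C)C)cc1O | intermediate
4 | 2,6-dihydroxy-3-(2-methylbut-3-en-2-yl)-4-oxocyclohexa-1,5-diene-1-carbaldehyde (racemic, not isolated) | O=CC1=C(O)C(C(C)(C)C=C)C(=O)C=C1O | intermediate
5 | 2,4,6-trihydroxy-3-(2-methylbut-3-en-2-yl)benzaldehyde | O=Cc1c(O)cc(O)c(C(C)(C)C=C)c1O | intermediate
6 | 2-hydroxy-3-(2-methylbut-3-en-2-yl)-4,6-bis[(triisopropylsilyl)oxy]benzaldehyde | O=Cc1c(O[Si](C(C)C)(C(C)C)C(C)C)cc(O[Si](C(C)C)(C(C)C)C(C)C)c(C(C)(C)C=C)c1O | intermediate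
7 | ethyl bromoacetate | CCOC(=O)CBr | starting material
8 | ethyl 2-{2-formyl-6-(2-methylbut-3-en-2-yl)-3,5-bis[(triisopropylsilyl)oxy]phenoxy}acetate (not isolated) | CCOC(=O)COc1c(C=O)c(O[Si](C(C)C)(C(C)C)C(C)C)cc(O[Si](C(C)C)(C(C)C)C(C)C)c1C(C)(C)C=C | intermediate
9 | ethyl 7-(2-methylbut-3-en-2-yl)-4,6-bis[(triisopropylsilyl)oxy]-1-benzofuran-2-carboxylate | CCOC(=O)c1cc2c(O[Si](C(C)C)(C(C)C)C(C)C)cc(O[Si](C(C)C)(C(C)C)C(C)C)c(C(C)(C)C=C)c2o1 | intermediate
10 | N-methoxy-N-methyl-7-(2-methylbut-3-en-2-yl)-4,6-bis[(triisopropylsilyl)oxy]-1-benzofuran-2-carboxamide | CON(C)C(=O)c1cc2c(O[Si](C(C)C)(C(C)C)C(C)C)cc(O[Si](C(C)C)(C(C)C)C(C)C)c(C(C)(C)C=C)c2o1 | intermediate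
11 | 2,2,6-trimethyl-4H-1,3-dioxin-4-one | CC1=CC(=O)OC(C)(C)O1 | starting material
12 | acetyl chloride | CC(=O)Cl | starting material
13 | 2,2-dimethyl-6-(2-oxopropyl)-4H-1,3-dioxin-4-one | CC(=O)CC1=CC(=O)OC(C)(C)O1 | intermediate
14 | 2,2-dimethyl-6-(6-methyl-2-oxohept-5-en-1-yl)-4H-1,3-dioxin-4-one | CC(C)=CCCC(=O)CC1=CC(=O)OC(C)(C)O1 | intermediate
15 | 6-[4-Bf-3-(3-methylbut-2-en-1-yl)-2,4-dioxobutyl]-2,2-dimethyl-4H-1,3-dioxin-4-one (racemic) | C=CC(C)(C)c1c(O[Si](C(C)C)(C(C)C)C(C)C)cc(O[Si](C(C)C)(C(C)C)C(C)C)c2cc(C(=O)C(CC=C(C)C)C(=O)CC3=CC(=O)OC(C)(C)O3)oc12 | intermediate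
16 | 7-Bf-6-(3-methylbut-2-en-1-yl)hept-1-ene-1,3,5,7-tetrone (acylketene, racemic, not isolated) | C=CC(C)(C)c1c(O[Si](C(C)C)(C(C)C)C(C)C)cc(O[Si](C(C)C)(C(C)C)C(C)C)c2cc(C(=O)C(CC=C(C)C)C(=O)CC(=O)C=C=O)oc12 | intermediate
17 | methyl 7-Bf-6-(3-methylbut-2-en-1-yl)-3,5,7-trioxoheptanoate (racemic, not isolated) | C=CC(C)(C)c1c(O[Si](C(C)C)(C(C)C)C(C)C)cc(O[Si](C(C)C)(C(C)C)C(C)C)c2cc(C(=O)C(CC=C(C)C)C(=O)CC(=O)CC(=O)OC)oc12 | intermediate
18 | methyl 2-Bf-2-hydroxy-3-(3-methylbut-2-en-1-yl)-4,6-dioxocyclohexane-1-carboxylate (mixture of stereoisomers, not isolated) | C=CC(C)(C)c1c(O[Si](C(C)C)(C(C)C)C(C)C)cc(O[Si](C(C)C)(C(C)C)C(C)C)c2cc(C3(O)C(CC=C(C)C)C(=O)CC(=O)C3C(=O)OC)oc12 | intermediate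
19 | methyl 2-Bf-4,6-dihydroxy-3-(3-methylbut-2-en-1-yl)benzoate | C=CC(C)(C)c1c(O[Si](C(C)C)(C(C)C)C(C)C)cc(O[Si](C(C)C)(C(C)C)C(C)C)c2cc(-c3c(CC=C(C)C)c(O)cc(O)c3C(=O)OC)oc12 | intermediate
20 | methyl 2-Bf-6-hydroxy-3-(3-methylbut-2-en-1-yl)-4-[(triisopropylsilyl)oxy]benzoate | C=CC(C)(C)c1c(O[Si](C(C)C)(C(C)C)C(C)C)cc(O[Si](C(C)C)(C(C)C)C(C)C)c2cc(-c3c(CC=C(C)C)c(O[Si](C(C)C)(C(C)C)C(C)C)cc(O)c3C(=O)OC)oc12 | intermediate
21 | 3-Bf-2-(hydroxymethyl)-4-(3-methylbut-2-en-1-yl)-5-[(triisopropylsilyl)oxy]phenol | C=CC(C)(C)c1c(O[Si](C(C)C)(C(C)C)C(C)C)cc(O[Si](C(C)C)(C(C)C)C(C)C)c2cc(-c3c(CC=C(C)C)c(O[Si](C(C)C)(C(C)C)C(C)C)cc(O)c3CO)oc12 | intermediate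
22 | isobutene (2-methylpropene) | CC(C)=C | starting material
23 | 5-Bf-6-methylidene-4-(3-methylbut-2-en-1-yl)-3-[(triisopropylsilyl)oxy]cyclohexa-2,4-dien-1-one (not isolated) | C=CC(C)(C)c1c(O[Si](C(C)C)(C(C)C)C(C)C)cc(O[Si](C(C)C)(C(C)C)C(C)C)c2cc(C3=C(CC=C(C)C)C(O[Si](C(C)C)(C(C)C)C(C)C)=CC(=O)C3=C)oc12 | intermediate
24 | 2-{2,2-dimethyl-6-(3-methylbut-2-en-1-yl)-7-[(triisopropylsilyl)oxy]-3,4-dihydro-2H-chromen-5-yl}-7-(2-methylbut-3-en-2-yl)-4,6-bis[(triisopropylsilyl)oxy]-1-benzofuran | C=CC(C)(C)c1c(O[Si](C(C)C)(C(C)C)C(C)C)cc(O[Si](C(C)C)(C(C)C)C(C)C)c2cc(-c3c(CC=C(C)C)c(O[Si](C(C)C)(C(C)C)C(C)C)cc4c3CCC(C)(C)O4)oc12 | intermediate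
25 | artopetelin C, 2-[7-hydroxy-2,2-dimethyl-6-(3-methylbut-2-en-1-yl)-3,4-dihydro-2H-chromen-5-yl]-7-(2-methylbut-3-en-2-yl)-1-benzofuran-4,6-diol | C=CC(C)(C)c1c(O)cc(O)c2cc(-c3c(CC=C(C)C)c(O)cc4c3CCC(C)(C)O4)oc12 | target

## Step count and least certain steps

Total: 13 steps. Longest linear sequence: 11 steps (steps 1 to 5, then 8 to 13); the dioxinone branch (steps 6 and 7) joins at step 8.

**Step 9 (key step).** The aryl ketone is conjugated with an electron-rich benzofuran and sits next to a tertiary carbon, so the ring-closing aldol addition may be slow. Slow closure would give time for O-cyclization of the polyketone to pyranones during the heating stage, for cleavage of the 2-alkyl-1,3-diketone, or for the aldol adduct to stall before dehydration. The fallback sets out from 15 and leaves the dioxinone closed. Et3N with 4 Å molecular sieves in CH2Cl2 at room temperature lets the dioxinone C5 position attack the aryl ketone directly, without a heating stage or a free ester, and dehydration should give the acetonide-bridged resorcylate 5-Bf-7-hydroxy-2,2-dimethyl-6-(3-methylbut-2-en-1-yl)-4H-1,3-benzodioxin-4-one F1. Silylation of its one phenol (TIPSCl, imidazole, DMF) would give 5-Bf-2,2-dimethyl-6-(3-methylbut-2-en-1-yl)-7-[(triisopropylsilyl)oxy]-4H-1,3-benzodioxin-4-one F2. LiAlH4 in THF at 0 °C then reduces the acylal carbonyl with loss of the acetonide, and the route is rejoined at 21.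

**Step 12.** The quinone methide may be consumed faster by self-condensation (attack by the free ring position of a second molecule, or dimerization) or by closure onto the nucleophilic C3 of the benzofuran than it is intercepted by a volatile, only moderately nucleophilic alkene. The fallback sets out from 21 and builds ring D one bond at a time:
- MnO2 in CH2Cl2 gives the salicylaldehyde 2-Bf-6-hydroxy-3-(3-methylbut-2-en-1-yl)-4-[(triisopropylsilyl)oxy]benzaldehyde F3.
- Wittig reaction with Ph3P=CHC(O)CH3 in PhMe at 80 °C gives the enone (E)-4-{2-Bf-6-hydroxy-3-(3-methylbut-2-en-1-yl)-4-[(triisopropylsilyl)oxy]phenyl}but-3-en-2-one F4.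
- Conjugate reduction with [(Ph3P)CuH]6 gives the ketone 4-{2-Bf-6-hydroxy-3-(3-methylbut-2-en-1-yl)-4-[(triisopropylsilyl)oxy]phenyl}butan-2-one F5.
- Excess MeMgBr in THF at 0 °C gives the tertiary alcohol 3-Bf-2-(3-hydroxy-3-methylbutyl)-4-(3-methylbut-2-en-1-yl)-5-[(triisopropylsilyl)oxy]phenol F6.
- Catalytic TsOH in CH2Cl2 at 0 °C closes the ether through the tertiary cation onto the only free phenol and returns to the route at 24. The prenyl group has no free phenol next to it at this stage.

**Step 8.** The nucleophilic carbon of the dianion is secondary and hindered. Acylation may be slow and incomplete, and proton transfer from the adduct or from the amide would use up the dianion. The fallback sets out from 10 and replaces the acylation by an aldol addition and an oxidation. i-Bu2AlH in THF at −78 °C reduces 10 to the aldehyde 7-(2-methylbut-3-en-2-yl)-4,6-bis[(triisopropylsilyl)oxy]-1-benzofuran-2-carbaldehyde F7. The dianion of 14 adds to it at −78 °C to give the aldol 6-[4-Bf-4-hydroxy-3-(3-methylbut-2-en-1-yl)-2-oxobutyl]-2,2-dimethyl-4H-1,3-dioxin-4-one F8 as a mixture of diastereomers. IBX in DMSO at room temperature oxidizes the alcohol and returns to the route at 15.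

**Step 4.** Carbonate and the amidine base at elevated temperature may remove or shift an aryl silyl group, after which the alkylating agent would attack the wrong oxygen. The phenol to be alkylated also lies between two ortho groups and may react slowly. The fallback sets out from 5 and uses base-stable ethers during the furan formation:
- MOMCl and i-Pr2NEt in CH2Cl2 give 2-hydroxy-4,6-bis(methoxymethoxy)-3-(2-methylbut-3-en-2-yl)benzaldehyde F9.
- 7 with K2CO3 in DMF at 100 °C gives ethyl 4,6-bis(methoxymethoxy)-7-(2-methylbut-3-en-2-yl)-1-benzofuran-2-carboxylate F10.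
- HCl in EtOH at 40 °C gives ethyl 4,6-dihydroxy-7-(2-methylbut-3-en-2-yl)-1-benzofuran-2-carboxylate F11.
- TIPSOTf and 2,6-lutidine in CH2Cl2 return to the route at 9.

**Step 3.** Site discrimination among three phenols may be insufficient: the hindered C4 hydroxyl may be silylated incompletely, or the chelated C2 hydroxyl may be silylated as well. The fallback sets out from 3 and silylates before the rearrangement. One equivalent of TIPSCl with imidazole in CH2Cl2 gives 2-hydroxy-4-[(3-methylbut-2-en-1-yl)oxy]-6-[(triisopropylsilyl)oxy]benzaldehyde F12. The Claisen rearrangement (PhNEt2, 180 °C) is then directed to the position between the chelated hydroxyl and the ether oxygen, away from the silyl ether, and gives 2,4-dihydroxy-3-(2-methylbut-3-en-2-yl)-6-[(triisopropylsilyl)oxy]benzaldehyde F13. Silylation of its non-chelated hydroxyl (TIPSCl, imidazole, DMF) returns to the route at 6.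

## Further compounds

F1 | step 9 | 5-Bf-7-hydroxy-2,2-dimethyl-6-(3-methylbut-2-en-1-yl)-4H-1,3-benzodioxin-4-one | C=CC(C)(C)c1c(O[Si](C(C)C)(C(C)C)C(C)C)cc(O[Si](C(C)C)(C(C)C)C(C)C)c2cc(-c3c(CC=C(C)C)c(O)cc4OC(C)(C)OC(=O)c34)oc12
F2 | step 9 | 5-Bf-2,2-dimethyl-6-(3-methylbut-2-en-1-yl)-7-[(triisopropylsilyl)oxy]-4H-1,3-benzodioxin-4-one | C=CC(C)(C)c1c(O[Si](C(C)C)(C(C)C)C(C)C)cc(O[Si](C(C)C)(C(C)C)C(C)C)c2cc(-c3c(CC=C(C)C)c(O[Si](C(C)C)(C(C)C)C(C)C)cc4OC(C)(C)OC(=O)c34)oc12
F3 | step 12 | 2-Bf-6-hydroxy-3-(3-methylbut-2-en-1-yl)-4-[(triisopropylsilyl)oxy]benzaldehyde | C=CC(C)(C)c1c(O[Si](C(C)C)(C(C)C)C(C)C)cc(O[Si](C(C)C)(C(C)C)C(C)C)c2cc(-c3c(CC=C(C)C)c(O[Si](C(C)C)(C(C)C)C(C)C)cc(O)c3C=O)oc12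
F4 | step 12 | (E)-4-{2-Bf-6-hydroxy-3-(3-methylbut-2-en-1-yl)-4-[(triisopropylsilyl)oxy]phenyl}but-3-en-2-one | C=CC(C)(C)c1c(O[Si](C(C)C)(C(C)C)C(C)C)cc(O[Si](C(C)C)(C(C)C)C(C)C)c2cc(-c3c(CC=C(C)C)c(O[Si](C(C)C)(C(C)C)C(C)C)cc(O)c3/C=C/C(C)=O)oc12
F5 | step 12 | 4-{2-Bf-6-hydroxy-3-(3-methylbut-2-en-1-yl)-4-[(triisopropylsilyl)oxy]phenyl}butan-2-one | C=CC(C)(C)c1c(O[Si](C(C)C)(C(C)C)C(C)C)cc(O[Si](C(C)C)(C(C)C)C(C)C)c2cc(-c3c(CC=C(C)C)c(O[Si](C(C)C)(C(C)C)C(C)C)cc(O)c3CCC(C)=O)oc12
F6 | step 12 | 3-Bf-2-(3-hydroxy-3-methylbutyl)-4-(3-methylbut-2-en-1-yl)-5-[(triisopropylsilyl)oxy]phenol | C=CC(C)(C)c1c(O[Si](C(C)C)(C(C)C)C(C)C)cc(O[Si](C(C)C)(C(C)C)C(C)C)c2cc(-c3c(CC=C(C)C)c(O[Si](C(C)C)(C(C)C)C(C)C)cc(O)c3CCC(C)(C)O)oc12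
F7 | step 8 | 7-(2-methylbut-3-en-2-yl)-4,6-bis[(triisopropylsilyl)oxy]-1-benzofuran-2-carbaldehyde | O=Cc1cc2c(O[Si](C(C)C)(C(C)C)C(C)C)cc(O[Si](C(C)C)(C(C)C)C(C)C)c(C(C)(C)C=C)c2o1
F8 | step 8 | 6-[4-Bf-4-hydroxy-3-(3-methylbut-2-en-1-yl)-2-oxobutyl]-2,2-dimethyl-4H-1,3-dioxin-4-one (mixture of diastereomers) | C=CC(C)(C)c1c(O[Si](C(C)C)(C(C)C)C(C)C)cc(O[Si](C(C)C)(C(C)C)C(C)C)c2cc(C(O)C(CC=C(C)C)C(=O)CC3=CC(=O)OC(C)(C)O3)oc12
F9 | step 4 | 2-hydroxy-4,6-bis(methoxymethoxy)-3-(2-methylbut-3-en-2-yl)benzaldehyde | O=Cc1c(OCOC)cc(OCOC)c(C(C)(C)C=C)c1O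
F10 | step 4 | ethyl 4,6-bis(methoxymethoxy)-7-(2-methylbut-3-en-2-yl)-1-benzofuran-2-carboxylate | CCOC(=O)c1cc2c(OCOC)cc(OCOC)c(C(C)(C)C=C)c2o1
F11 | step 4 | ethyl 4,6-dihydroxy-7-(2-methylbut-3-en-2-yl)-1-benzofuran-2-carboxylate | CCOC(=O)c1cc2c(O)cc(O)c(C(C)(C)C=C)c2o1
F12 | step 3 | 2-hydroxy-4-[(3-methylbut-2-en-1-yl)oxy]-6-[(triisopropylsilyl)oxy]benzaldehyde | O=Cc1c(O)cc(OCC=C(C)C)cc1O[Si](C(C)C)(C(C)C)C(C)C
F13 | step 3 | 2,4-dihydroxy-3-(2-methylbut-3-en-2-yl)-6-[(triisopropylsilyl)oxy]benzaldehyde | O=Cc1c(O[Si](C(C)C)(C(C)C)C(C)C)cc(O)c(C(C)(C)C=C)c1O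
A1 | alternative 1 | 2-diazo-1-{5-[2,2-dimethyl-6-(3-methylbut-2-en-1-yl)-7-(pivaloyloxy)-3,4-dihydro-2H-chromen-5-yl]furan-2-yl}ethan-1-one | [N-]=[N+]=CC(=O)c1ccc(-c2c(CC=C(C)C)c(OC(=O)C(C)(C)C)cc3OC(C)(C)CCc23)o1
A2 | alternative 1 | ethynyloxy(triisopropyl)silane | C#CO[Si](C(C)C)(C(C)C)C(C)C
A3 | alternative 1 | 5-{4-hydroxy-6-[(triisopropylsilyl)oxy]-1-benzofuran-2-yl}-2,2-dimethyl-6-(3-methylbut-2-en-1-yl)-3,4-dihydro-2H-chromen-7-yl pivalate | Oc1cc(O[Si](C(C)C)(C(C)C)C(C)C)cc2oc(-c3c(CC=C(C)C)c(OC(=O)C(C)(C)C)cc4OC(C)(C)CCc34)cc12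
A4 | alternative 2 | {2-[(7-{[tert-butyl(dimethyl)silyl]oxy}-2,2-dimethyl-6-(3-methylbut-2-en-1-yl)-3,4-dihydro-2H-chromene-5-carbonyl)oxy]-4,6-bis{[tert-butyl(dimethyl)silyl]oxy}-3-(2-methylbut-3-en-2-yl)benzyl}triphenylphosphonium bromide | [Br-].C=CC(C)(C)c1c(O[Si](C)(C)C(C)(C)C)cc(O[Si](C)(C)C(C)(C)C)c(C[P+](c2ccccc2)(c2ccccc2)c2ccccc2)c1OC(=O)c1c(CC=C(C)C)c(O[Si](C)(C)C(C)(C)C)cc2OC(C)(C)CCc12
A5 | alternative 2 | tri-O-(tert-butyldimethylsilyl) artopetelin C | C=CC(C)(C)c1c(O[Si](C)(C)C(C)(C)C)cc(O[Si](C)(C)C(C)(C)C)c2cc(-c3c(CC=C(C)C)c(O[Si](C)(C)C(C)(C)C)cc4OC(C)(C)CCc34)oc12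
A6 | alternative 3 | methyl 2-(3-acetyl-5-{2,2-dimethyl-6-(3-methylbut-2-en-1-yl)-7-[(triisopropylsilyl)oxy]-3,4-dihydro-2H-chromen-5-yl}furan-2-yl)-3,3-dimethylpent-4-enoate (racemic) | COC(=O)C(c1oc(-c2c(CC=C(C)C)c(O[Si](C(C)C)(C(C)C)C(C)C)cc3OC(C)(C)CCc23)cc1C(C)=O)C(C)(C)C=C
A7 | alternative 3 | 3'-O-(triisopropylsilyl) artopetelin C | C=CC(C)(C)c1c(O)cc(O)c2cc(-c3c(CC=C(C)C)c(O[Si](C(C)C)(C(C)C)C(C)C)cc4OC(C)(C)CCc34)oc12
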